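The route rests on opening the furan ring of the benzofuran at O1–C7a and C3–C3a. C7a carries the ring oxygen and lies between the methoxy-bearing C7 and the ring-fusion carbon C3a, so an aryl iodide with iodine at C7a, methoxy at C7 and a free C–H at C3a maps onto the benzo ring. A palladium/norbornene annulation with an aryl oxirane then alkylates that ortho C–H with the epoxide CH2 (C3) and closes the dihydrofuran by ipso C–O coupling in one operation. The precursors are 4-[3-(benzyloxy)propyl]-1-iodo-2-methoxybenzene and racemic O-benzyl guaiacyl oxirane; dehydrogenation, C3 formylation and a single global debenzylation complete the route.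

Key step: step 4

Assumption: 2-bromo-5-iodoanisole is taken as a catalogue compound, and the epoxide is used as the racemate because the stereocentre it carries is erased when the furan ring is aromatised.

Step 1
Reactants: 1 allyl benzyl ether; 2 2-bromo-5-iodoanisole (1-bromo-4-iodo-2-methoxybenzene)
Product: 4 4-[3-(benzyloxy)propyl]-1-bromo-2-methoxybenzene, via alkylborane 3 (not isolated)
Conditions: 9-BBN, THF, 0 °C → rt; then 2, PdCl2(dppf) (3 mol %), aq K3PO4, DMF, rt → 40 °C
Reagents that add atoms: none
Why: 9-BBN hydroborates the terminal alkene in the anti-Markovnikov sense and the primary alkylborane should undergo B-alkyl Suzuki–Miyaura coupling only at the C–I bond, where oxidative addition is far faster than at the C–Br bond flanked by the methoxy group; the side-chain oxygen is carried as a benzyl ether because that group withstands the chloroiminium reagent of step 6 and can leave together with the phenolic benzyl group in step 7.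

Step 2
Reactants: 4 4-[3-(benzyloxy)propyl]-1-bromo-2-methoxybenzene
Product: 5 4-[3-(benzyloxy)propyl]-1-iodo-2-methoxybenzene
Conditions: NaI (2 equiv), CuI (5 mol %), trans-N,N'-dimethylcyclohexane-1,2-diamine (10 mol %), 1,4-dioxane, 110 °C
Reagents that add atoms: sodium iodide, [Na+].[I-]
Why: Copper-catalysed aromatic Finkelstein exchange with a diamine ligand should convert the bromide into the iodide needed for step 4, the equilibrium being pulled over by NaBr precipitating from dioxane while both ethers stay untouched.

Step 3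
Reactants: 6 O-benzylvanillin (4-(benzyloxy)-3-methoxybenzaldehyde)
Product: 7 racemic 2-[4-(benzyloxy)-3-methoxyphenyl]oxirane
Conditions: trimethylsulfonium iodide, NaH, DMSO/THF, 0 °C → rt; filtration through basic alumina
Reagents that add atoms: trimethylsulfonium iodide, C[S+](C)C.[I-]
Why: Corey–Chaykovsky epoxidation, in which the sulfonium methylide adds to the aldehyde and the alkoxide displaces dimethyl sulfide to close the oxirane; with no facial bias the new stereocentre forms as the racemate, which suffices because it is removed in step 5, and the acid-sensitive product is kept on basic media and used promptly.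

Step 4
Reactants: 5 4-[3-(benzyloxy)propyl]-1-iodo-2-methoxybenzene; 7 racemic 2-[4-(benzyloxy)-3-methoxyphenyl]oxirane
Product: 8 racemic 2-[4-(benzyloxy)-3-methoxyphenyl]-5-[3-(benzyloxy)propyl]-7-methoxy-2,3-dihydro-1-benzofuran
Conditions: Pd(OAc)2 (5 mol %), XPhos (10 mol %), potassium 5-norbornene-2-carboxylate (0.5 equiv), K2CO3 (1.5 equiv), NMP, 60 °C; 7 (2 equiv) added in portions
Reagents that add atoms: none
Why: Zerovalent palladium should insert into the C–I bond of 5, norbornene carbopalladation and palladation of the one free ortho C–H then give the aryl–norbornyl palladacycle of divalent palladium, which opens 7 by SN2-type oxidative addition at the unsubstituted CH2 to a tetravalent palladium alkoxide; reductive elimination forms C3–C3a, β-carbon elimination expels norbornene, and C–O reductive elimination at the ipso carbon forms O1–C7a. The closest known reaction type is the Catellani ortho-alkylation with ipso termination, in its established form as the annulation of aryl iodides with epoxides to 2,3-dihydrobenzofurans. The dihydrofuran ring closes by C(sp2)–O reductive elimination from a six-membered aryl palladium alkoxide chelate, formally a 5-exo closure onto C7a. The C2 stereocentre is the epoxide carbinol carbon, whose C–O bond is never broken, so it is fixed by the epoxide alone and racemic 7 gives racemic 8. The step needs mono-alkylation at C3a and opening of the epoxide at its terminal carbon: the C7 methoxy group blocks the second ortho position and drives norbornene extrusion, while attack at the less hindered CH2, a mild carbonate base, the absence of Lewis acids and portionwise addition of excess 7 should hold back rearrangement to the arylacetaldehyde.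

Step 5
Reactants: 8 racemic 2-[4-(benzyloxy)-3-methoxyphenyl]-5-[3-(benzyloxy)propyl]-7-methoxy-2,3-dihydro-1-benzofuran
Product: 9 2-[4-(benzyloxy)-3-methoxyphenyl]-5-[3-(benzyloxy)propyl]-7-methoxy-1-benzofuran
Conditions: DDQ (1.2 equiv), 1,4-dioxane, 80 °C, dark
Reagents that add atoms: none
Why: DDQ dehydrogenation, in which hydride abstraction from C2–H (benzylic to the para-benzyloxy aryl ring and α to O1) and loss of a C3 proton should aromatise the furan ring and delete the C2 stereocentre, while the benzyl ethers and the side-chain benzylic CH2 react far more slowly when only a slight excess of oxidant is used.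

Step 6
Reactants: 9 2-[4-(benzyloxy)-3-methoxyphenyl]-5-[3-(benzyloxy)propyl]-7-methoxy-1-benzofuran
Product: 11 2-[4-(benzyloxy)-3-methoxyphenyl]-5-[3-(benzyloxy)propyl]-7-methoxy-1-benzofuran-3-carbaldehyde, via iminium chloride 10 (not isolated)
Conditions: POCl3 (3 equiv), DMF, 0 → 70 °C; then ice–H2O
Reagents that add atoms: N,N-dimethylformamide, CN(C)C=O; water, O
Why: Vilsmeier–Haack formylation, in which C3, the β-carbon of the O1–C2=C3 enol ether conjugated to the para-benzyloxy aryl ring, should be the most nucleophilic position toward the weakly electrophilic chloroiminium ion, and hydrolysis of the iminium salt on work-up releases the aldehyde while both benzyl ethers are inert.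

Step 7
Reactants: 11 2-[4-(benzyloxy)-3-methoxyphenyl]-5-[3-(benzyloxy)propyl]-7-methoxy-1-benzofuran-3-carbaldehyde
Product: 12 2-(4-hydroxy-3-methoxyphenyl)-5-(3-hydroxypropyl)-7-methoxy-1-benzofuran-3-carbaldehyde
Conditions: BCl3 (6 equiv), pentamethylbenzene (6 equiv), CH2Cl2, −78 → −20 °C; then H2O
Reagents that add atoms: none
Why: Lewis acid debenzylation, in which BCl3 ionises both benzyl ethers at low temperature and pentamethylbenzene traps the benzyl cations by Friedel–Crafts alkylation, so the aldehyde, the two aryl methyl ethers and the electron-rich rings should be spared and aqueous work-up frees the phenol and the primary alcohol.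

Compound list
1 | allyl benzyl ether | C=CCOCc1ccccc1 | starting material
2 | 2-bromo-5-iodoanisole (1-bromo-4-iodo-2-methoxybenzene) | COc1cc(I)ccc1Br | starting material
3 | 9-[3-(benzyloxy)propyl]-9-borabicyclo[3.3.1]nonane | c1ccccc1COCCCB1C2CCCC1CCC2 | intermediate
4 | 4-[3-(benzyloxy)propyl]-1-bromo-2-methoxybenzene | COc1cc(CCCOCc2ccccc2)ccc1Br | intermediate
5 | 4-[3-(benzyloxy)propyl]-1-iodo-2-methoxybenzene | COc1cc(CCCOCc2ccccc2)ccc1I | intermediate
6 | O-benzylvanillin (4-(benzyloxy)-3-methoxybenzaldehyde) | COc1cc(C=O)ccc1OCc1ccccc1 | starting material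
7 | racemic 2-[4-(benzyloxy)-3-methoxyphenyl]oxirane | COc1cc(C2CO2)ccc1OCc1ccccc1 | intermediate
8 | racemic 2-[4-(benzyloxy)-3-methoxyphenyl]-5-[3-(benzyloxy)propyl]-7-methoxy-2,3-dihydro-1-benzofuran | COc1cc(CCCOCc2ccccc2)cc2CC(c3ccc(OCc4ccccc4)c(OC)c3)Oc12 | intermediate
9 | 2-[4-(benzyloxy)-3-methoxyphenyl]-5-[3-(benzyloxy)propyl]-7-methoxy-1-benzofuran | COc1cc(CCCOCc2ccccc2)cc2cc(-c3ccc(OCc4ccccc4)c(OC)c3)oc12 | intermediate
10 | N-{[2-(4-(benzyloxy)-3-methoxyphenyl)-5-(3-(benzyloxy)propyl)-7-methoxy-1-benzofuran-3-yl]methylidene}-N-methylmethanaminium chloride | C[N+](C)=Cc1c(-c2ccc(OCc3ccccc3)c(OC)c2)oc2c(OC)cc(CCCOCc3ccccc3)cc12.[Cl-] | intermediate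
11 | 2-[4-(benzyloxy)-3-methoxyphenyl]-5-[3-(benzyloxy)propyl]-7-methoxy-1-benzofuran-3-carbaldehyde | COc1cc(CCCOCc2ccccc2)cc2c(C=O)c(-c3ccc(OCc4ccccc4)c(OC)c3)oc12 | intermediate
12 | 2-(4-hydroxy-3-methoxyphenyl)-5-(3-hydroxypropyl)-7-methoxy-1-benzofuran-3-carbaldehyde | COc1cc(-c2oc3c(OC)cc(CCCO)cc3c2C=O)ccc1O | target

Total step count: 7. Longest linear sequence: 6 (steps 1, 2, 4, 5, 6, 7); the epoxide branch (step 3) joins at step 4.

Steps most likely to fail

Step 4. The electron-rich aryl epoxide may isomerise to the arylacetaldehyde, or open at its benzylic carbon, before the palladacycle captures it. The fallback leaves the palladium/norbornene manifold for a Sonogashira coupling with cyclisation; it sets out from 5 and 6 and comes back to the route at 9, so that step 5 is bypassed. Copper-catalysed hydroxylation of 5 (CuI, 1,10-phenanthroline, KOH, DMSO/H2O, 100 °C) would give 4-[3-(benzyloxy)propyl]-2-methoxyphenol F1. Iodination ortho to the hydroxyl group (I2, NaHCO3, THF/H2O; the para position is blocked) would give 4-[3-(benzyloxy)propyl]-2-iodo-6-methoxyphenol F2. Ohira–Bestmann homologation of 6 (dimethyl (1-diazo-2-oxopropyl)phosphonate, K2CO3, MeOH) would give 1-(benzyloxy)-4-ethynyl-2-methoxybenzene F3. Sonogashira coupling of F2 with F3 (PdCl2(PPh3)2, CuI, Et3N, DMF, 60 °C) should give 4-[3-(benzyloxy)propyl]-2-{[4-(benzyloxy)-3-methoxyphenyl]ethynyl}-6-methoxyphenol F4, which should cyclise in the same flask by 5-endo-dig attack of the phenol oxygen on the alkyne to give 9.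

Step 6. The weak chloroiminium electrophile may fail to engage C3 without forcing temperatures, at which conversion stalls or the substrate degrades. The fallback replaces electrophilic formylation by bromination and formylation of an aryllithium; it sets out from 9 and comes back at 11. NBS in MeCN at 0 °C in the dark should brominate C3 to give 2-[4-(benzyloxy)-3-methoxyphenyl]-5-[3-(benzyloxy)propyl]-3-bromo-7-methoxy-1-benzofuran F5. Bromine–lithium exchange (n-BuLi, THF, −78 °C) would give {2-[4-(benzyloxy)-3-methoxyphenyl]-5-[3-(benzyloxy)propyl]-7-methoxy-1-benzofuran-3-yl}lithium F6, which is quenched with DMF and then aqueous NH4Cl to give 11.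

Step 7. Cleavage of the aliphatic benzyl ether may stay incomplete at low temperature, and warming to drive it may cost an aryl methyl ether. The fallback changes the protecting-group plan so that the last step is an ester methanolysis; it sets out from 9 and comes back at the target 12. Hydrogenolysis of 9 (H2, Pd/C, EtOAc/MeOH, rt), carried out before any aldehyde is present, would give 4-[5-(3-hydroxypropyl)-7-methoxy-1-benzofuran-2-yl]-2-methoxyphenol F7. Acetylation (Ac2O, pyridine, DMAP) would give 4-[5-(3-acetoxypropyl)-7-methoxy-1-benzofuran-2-yl]-2-methoxyphenyl acetate F8. Formylation as in step 6 (POCl3, DMF; then H2O) would pass through N-{[2-(4-acetoxy-3-methoxyphenyl)-5-(3-acetoxypropyl)-7-methoxy-1-benzofuran-3-yl]methylidene}-N-methylmethanaminium chloride F9 to 4-[5-(3-acetoxypropyl)-3-formyl-7-methoxy-1-benzofuran-2-yl]-2-methoxyphenyl acetate F10. K2CO3 in MeOH at rt would then remove both acetates and give 12.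

Further compounds
F1 | step 4 | 4-[3-(benzyloxy)propyl]-2-methoxyphenol | COc1cc(CCCOCc2ccccc2)ccc1O
F2 | step 4 | 4-[3-(benzyloxy)propyl]-2-iodo-6-methoxyphenol | COc1cc(CCCOCc2ccccc2)cc(I)c1O
F3 | step 4 | 1-(benzyloxy)-4-ethynyl-2-methoxybenzene | COc1cc(C#C)ccc1OCc1ccccc1
F4 | step 4 | 4-[3-(benzyloxy)propyl]-2-{[4-(benzyloxy)-3-methoxyphenyl]ethynyl}-6-methoxyphenol | COc1cc(CCCOCc2ccccc2)cc(C#Cc2ccc(OCc3ccccc3)c(OC)c2)c1O
F5 | step 6 | 2-[4-(benzyloxy)-3-methoxyphenyl]-5-[3-(benzyloxy)propyl]-3-bromo-7-methoxy-1-benzofuran | COc1cc(CCCOCc2ccccc2)cc2c(Br)c(-c3ccc(OCc4ccccc4)c(OC)c3)oc12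
F6 | step 6 | {2-[4-(benzyloxy)-3-methoxyphenyl]-5-[3-(benzyloxy)propyl]-7-methoxy-1-benzofuran-3-yl}lithium | [Li]c1c(-c2ccc(OCc3ccccc3)c(OC)c2)oc2c(OC)cc(CCCOCc3ccccc3)cc12
F7 | step 7 | 4-[5-(3-hydroxypropyl)-7-methoxy-1-benzofuran-2-yl]-2-methoxyphenol | COc1cc(-c2cc3cc(CCCO)cc(OC)c3o2)ccc1O
F8 | step 7 | 4-[5-(3-acetoxypropyl)-7-methoxy-1-benzofuran-2-yl]-2-methoxyphenyl acetate | COc1cc(-c2cc3cc(CCCOC(C)=O)cc(OC)c3o2)ccc1OC(C)=O
F9 | step 7 | N-{[2-(4-acetoxy-3-methoxyphenyl)-5-(3-acetoxypropyl)-7-methoxy-1-benzofuran-3-yl]methylidene}-N-methylmethanaminium chloride | C[N+](C)=Cc1c(-c2ccc(OC(C)=O)c(OC)c2)oc2c(OC)cc(CCCOC(C)=O)cc12.[Cl-]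
F10 | step 7 | 4-[5-(3-acetoxypropyl)-3-formyl-7-methoxy-1-benzofuran-2-yl]-2-methoxyphenyl acetate | COc1cc(-c2oc3c(OC)cc(CCCOC(C)=O)cc3c2C=O)ccc1OC(C)=O
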